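**Retrosynthetic overview**
1. Target ⇐ oxidation of the C3 alcohol ⇐ MeMgBr addition to the cyclohexanone of the oxepane–cyclohexane half.
2. Oxepane and cyclohexanone ⇐ one epoxide-opening cascade of a bis-epoxide (Shi epoxidation) carrying a Z-silyl enol ether ⇐ 1,4-hydrosilylation of an enone ⇐ Horner–Wadsworth–Emmons union of a hydroazulene aldehyde with a diepoxy keto phosphonate.
3. Aldehyde ⇐ Claisen rearrangement ⇐ oxazaborolidine reduction ⇐ hydroazulenone ⇐ SmI2 ketyl–enone closure of the cyclopentanol ring.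
4. Its precursor ⇐ new organocatalytic asymmetric vinylogous Mukaiyama–Michael addition of an achiral cycloheptatrienyl silyl ether to methyl vinyl ketone; seven-membered ring ⇐ Saegusa–Ito ring expansion of 2,4,4-trimethylcyclohexenone.
5. Ring order: cycloheptadienone, then cyclopentanol, then (after fragment union) oxepane and cyclohexane together.

Assumption: the stereostructure is taken exactly as written in the SMILES; 2,4,4-trimethylcyclohex-2-en-1-one, methyl vinyl ketone, geranyl bromide, dimethyl (2-oxopropyl)phosphonate and the D-fructose-derived Shi ketone are bought. Nothing here has been run; conditions are proposals.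

**Route**

Step 1
Reactants: 1 2,4,4-trimethylcyclohex-2-en-1-one
Product: 2 trimethyl[(4,4,6-trimethylcyclohexa-1,5-dien-1-yl)oxy]silane
Conditions: LiN(iPr)2, THF, −78 °C; TMSCl, −78 → 0 °C
Reagents that add atoms: chlorotrimethylsilane, C[Si](C)(C)Cl
Why: Kinetic deprotonation at the only sp3 α-carbon followed by O-silylation gives the cross-conjugated 2-silyloxy diene (silyl enol ether formation).

Step 2
Reactants: 2 trimethyl[(4,4,6-trimethylcyclohexa-1,5-dien-1-yl)oxy]silane
Product: 3 trimethyl[(2,4,4-trimethylbicyclo[4.1.0]hept-2-en-1-yl)oxy]silane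
Conditions: CH2I2, Zn(Cu) couple, Et2O, reflux
Reagents that add atoms: diiodomethane, ICI
Why: Simmons–Smith cyclopropanation takes place at the electron-rich silyl enol ether double bond and not at the trisubstituted alkene; the two racemic stereocentres are erased in step 3.

Step 3
Reactants: 3 trimethyl[(2,4,4-trimethylbicyclo[4.1.0]hept-2-en-1-yl)oxy]silane
Product: 5 2,4,4-trimethylcyclohepta-2,6-dien-1-one, via beta-chloro ketone 4 (not isolated)
Conditions: FeCl3, DMF, 0 °C → rt; then NaOAc, MeOH, reflux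
Reagents that add atoms: iron trichloride, Cl[Fe](Cl)Cl (supplies the chlorine of 4 only)
Why: Saegusa–Ito ring expansion, in which one-electron oxidation of the siloxycyclopropane cleaves the internal cyclopropane bond to a ring-enlarged β-keto radical that is chlorinated, and acetate then eliminates HCl to the achiral cross-conjugated dienone.

Step 4
Reactants: 5 2,4,4-trimethylcyclohepta-2,6-dien-1-one
Product: 6 tert-butyl(dimethyl)[(5,5,7-trimethylcyclohepta-1,3,6-trien-1-yl)oxy]silane
Conditions: TBSOTf, Et3N, CH2Cl2, 0 °C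
Reagents that add atoms: tert-butyldimethylsilyl triflate, CC(C)(C)[Si](C)(C)OS(=O)(=O)C(F)(F)F
Why: O-silylation of the dienone and loss of the only available γ-proton give the linear, achiral silyl trienol ether (extended silyl enol ether formation), which has no hydrogen on its sp3 ring carbon and so cannot undergo 1,5-hydrogen shifts.

Step 5
Reactants: 6 tert-butyl(dimethyl)[(5,5,7-trimethylcyclohepta-1,3,6-trien-1-yl)oxy]silane, 7 but-3-en-2-one (methyl vinyl ketone)
Product: 9 (5R)-2,4,4-trimethyl-5-(3-oxobutyl)cyclohepta-2,6-dien-1-one, via silyl enol ether 8 (not isolated)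
Conditions: confined BINOL-derived imidodiphosphorimidate Brønsted acid (IDPi, 3 mol%, enantiomer chosen by a small-scale test to give 5R), toluene, −70 °C; then 1 M HCl, THF, 0 °C
Reagents that add atoms: none
Why: Proposed new method: the IDPi acid is silylated in situ by 6, and the resulting silylium–IDPi ion pair activates 7 as its O-silyl oxocarbenium ion inside the chiral anion pocket; the trienol ether attacks the unsubstituted enone terminus through its γ-carbon (largest HOMO coefficient, α-carbon shielded by the silyloxy group) while the confined anion differentiates the two enantiotopic faces of the nucleophile and so sets C5 (R), and silyl transfer from the O-silyl dienone cation back to the anion closes the cycle; the closest known reactions are IDPi-catalysed Mukaiyama–Michael additions of silyl ketene acetals to unsaturated esters and ketones and disulfonimide-catalysed vinylogous Mukaiyama aldol reactions, neither of which has been shown for a cyclic cross-conjugated silyl trienol ether or for a stereocentre created only on the vinylogous nucleophile next to a quaternary carbon.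

Step 6
Reactants: 9 (5R)-2,4,4-trimethyl-5-(3-oxobutyl)cyclohepta-2,6-dien-1-one
Product: 10 (3R,3aR,8aR)-3-hydroxy-3,6,8,8-tetramethyl-2,3,3a,4,8,8a-hexahydroazulen-5(1H)-one
Conditions: SmI2 (2.2 equiv), t-BuOH (2 equiv), THF, −78 → −40 °C
Reagents that add atoms: none
Why: Ketyl–enone radical cyclization, in which the samarium ketyl of the methyl ketone adds 5-exo to the β-carbon of the unsubstituted enone arm; the tether on C5 enforces the cis ring fusion, the samarium-bound oxygen turns away from the enone (anti rule of ketyl–olefin cyclizations) so the hydroxyl ends cis to both ring-fusion hydrogens, and the samarium dienolate is protonated at the α-carbon to leave the methyl-substituted enone intact.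

Step 7
Reactants: 10 (3R,3aR,8aR)-3-hydroxy-3,6,8,8-tetramethyl-2,3,3a,4,8,8a-hexahydroazulen-5(1H)-one
Product: 11 (1R,3aR,7S,8aR)-1,4,4,6-tetramethyl-1,2,3,3a,4,7,8,8a-octahydroazulene-1,7-diol
Conditions: (R)-2-methyl-CBS-oxazaborolidine (20 mol%), catecholborane, toluene, −78 °C
Reagents that add atoms: none
Why: Corey–Bakshi–Shibata reduction, in which the metal-free oxazaborolidine treats the α-methyl alkenyl arm as the large group and delivers hydride 1,2 under catalyst control to give the (7S)-allylic alcohol, with the hydroxyl on the ring face opposite to the ring-fusion hydrogens.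

Step 8
Reactants: 11 (1R,3aR,7S,8aR)-1,4,4,6-tetramethyl-1,2,3,3a,4,7,8,8a-octahydroazulene-1,7-diol
Product: 13 2-[(1R,3aR,5S,8aR)-1-hydroxy-1,4,4,6-tetramethyl-1,2,3,3a,4,5,8,8a-octahydroazulen-5-yl]acetaldehyde, via allyl vinyl ether 12 (not isolated)
Conditions: Pd(OAc)2 (5 mol%), 1,10-phenanthroline, butyl vinyl ether, 60 °C; concentrate; xylenes, 150 °C, sealed tube
Reagents that add atoms: butyl vinyl ether, C=COCCCC
Why: Palladium-catalysed transfer vinylation of the secondary allylic alcohol (the tertiary alcohol is too hindered) followed by thermal Claisen rearrangement, whose suprafacial [3,3] shift delivers the CH2CHO group to C5 on the face that carried the oxygen, setting C5 (S) and moving the double bond into its final position.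

Step 9
Reactants: 14 dimethyl (2-oxopropyl)phosphonate, 15 geranyl bromide
Product: 16 dimethyl [(5E)-6,10-dimethyl-2-oxoundeca-5,9-dien-1-yl]phosphonate
Conditions: NaH, THF, 0 °C; n-BuLi, 0 °C; then 15, 0 °C → rt
Reagents that add atoms: none
Why: The dianion of the β-keto phosphonate is alkylated at its more basic terminal carbon by SN2 displacement of the allylic bromide with retention of the E geometry (dianion γ-alkylation).

Step 10
Reactants: 16 dimethyl [(5E)-6,10-dimethyl-2-oxoundeca-5,9-dien-1-yl]phosphonate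
Product: 17 dimethyl (4-{(2R,3R)-3-[2-((2R)-3,3-dimethyloxiran-2-yl)ethyl]-3-methyloxiran-2-yl}-2-oxobutyl)phosphonate
Conditions: D-fructose-derived Shi ketone (1,2:4,5-di-O-isopropylidene-β-D-erythro-2,3-hexodiulo-2,6-pyranose, 0.6 equiv), KHSO5 (as Oxone, 2KHSO5·KHSO4·K2SO4), K2CO3, Bu4NHSO4, MeCN–CH2(OMe)2–aqueous borate buffer, 0 °C
Reagents that add atoms: potassium peroxymonosulfate, [K+].[O-]S(=O)(=O)OO
Why: Shi epoxidation, in which the chiral dioxirane transfers oxygen through a spiro transition state to the same face sense of both electron-rich trisubstituted alkenes (R,R and R epoxides), while the keto phosphonate, un-ionised at this pH, is not oxidised; this metal-free step sets the first stereocentres of the left half.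

Step 11
Reactants: 13 2-[(1R,3aR,5S,8aR)-1-hydroxy-1,4,4,6-tetramethyl-1,2,3,3a,4,5,8,8a-octahydroazulen-5-yl]acetaldehyde, 17 dimethyl (4-{(2R,3R)-3-[2-((2R)-3,3-dimethyloxiran-2-yl)ethyl]-3-methyloxiran-2-yl}-2-oxobutyl)phosphonate
Product: 18 (4E)-1-{(2R,3R)-3-[2-((2R)-3,3-dimethyloxiran-2-yl)ethyl]-3-methyloxiran-2-yl}-6-[(1R,3aR,5S,8aR)-1-hydroxy-1,4,4,6-tetramethyl-1,2,3,3a,4,5,8,8a-octahydroazulen-5-yl]hex-4-en-3-one
Conditions: LiCl, DBU, MeCN, 0 °C → rt
Reagents that add atoms: none
Why: Horner–Wadsworth–Emmons olefination under Masamune–Roush conditions joins the fragments as the E-enone and is mild enough for the epoxides and the free tertiary alcohol.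

Step 12
Reactants: 18 (4E)-1-{(2R,3R)-3-[2-((2R)-3,3-dimethyloxiran-2-yl)ethyl]-3-methyloxiran-2-yl}-6-[(1R,3aR,5S,8aR)-1-hydroxy-1,4,4,6-tetramethyl-1,2,3,3a,4,5,8,8a-octahydroazulen-5-yl]hex-4-en-3-one
Product: 19 triethyl({(3Z)-1-{(2R,3R)-3-[2-((2R)-3,3-dimethyloxiran-2-yl)ethyl]-3-methyloxiran-2-yl}-6-[(1R,3aR,5S,8aR)-1-hydroxy-1,4,4,6-tetramethyl-1,2,3,3a,4,5,8,8a-octahydroazulen-5-yl]hex-3-en-3-yl}oxy)silane
Conditions: Et3SiH, RhCl(PPh3)3 (2 mol%), benzene, 50 °C
Reagents that add atoms: triethylsilane, CC[SiH](CC)CC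
Why: Rhodium-catalysed 1,4-hydrosilylation of the s-cis enone gives the silyl enol ether regiospecifically on the side of the former alkene and mainly as the Z isomer, a regiochemistry that direct enolization of the saturated ketone could not provide; epoxides, the trisubstituted alkene and the hindered tertiary alcohol are inert.

Step 13
Reactants: 19 triethyl({(3Z)-1-{(2R,3R)-3-[2-((2R)-3,3-dimethyloxiran-2-yl)ethyl]-3-methyloxiran-2-yl}-6-[(1R,3aR,5S,8aR)-1-hydroxy-1,4,4,6-tetramethyl-1,2,3,3a,4,5,8,8a-octahydroazulen-5-yl]hex-3-en-3-yl}oxy)silane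
Product: 21 (3R,5aR,6R,9aR)-3-hydroxy-6-{2-[(1R,3aR,5S,8aR)-1-hydroxy-1,4,4,6-tetramethyl-1,2,3,3a,4,5,8,8a-octahydroazulen-5-yl]ethyl}-2,2,5a-trimethyloctahydro-1-benzoxepin-7(2H)-one, via bis-triethylsilyl ether 20 (not isolated)
Conditions: TESOTf (2.5 equiv), 2,6-di-tert-butyl-4-methylpyridine, CH2Cl2, −78 °C; then TBAF, THF, 0 °C → rt
Reagents that add atoms: triethylsilyl triflate, CC[Si](CC)(CC)OS(=O)(=O)C(F)(F)F (supplies one silyl group of 20 only)
Why: Lewis-acid-triggered tandem oxa- and carbacyclization of a polyepoxide, in which silyl activation of the terminal epoxide is followed by attack of the internal epoxide oxygen at its tertiary carbon (oxepane, epoxonium ion) and then by anti attack of the Z-silyl enol ether at the tertiary epoxonium carbon through a chair transition state, giving the trans-fused rings with C9a retained, C5a inverted and the C6 side chain equatorial; fluoride then removes both silyl groups and equilibrates any minor C6 epimer to this more stable one.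

Step 14
Reactants: 21 (3R,5aR,6R,9aR)-3-hydroxy-6-{2-[(1R,3aR,5S,8aR)-1-hydroxy-1,4,4,6-tetramethyl-1,2,3,3a,4,5,8,8a-octahydroazulen-5-yl]ethyl}-2,2,5a-trimethyloctahydro-1-benzoxepin-7(2H)-one
Product: 22 (3R,5aR,6R,7S,9aR)-6-{2-[(1R,3aR,5S,8aR)-1-hydroxy-1,4,4,6-tetramethyl-1,2,3,3a,4,5,8,8a-octahydroazulen-5-yl]ethyl}-2,2,5a,7-tetramethyldecahydro-1-benzoxepine-3,7-diol
Conditions: MeMgBr (6 equiv), THF, −78 → 0 °C
Reagents that add atoms: methylmagnesium bromide, C[Mg]Br
Why: Grignard addition after deprotonation of the two hydroxyls, with equatorial attack because the axial path is blocked by the 1,3-diaxial angular methyl group, gives the axial tertiary alcohol (7S).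

Step 15
Reactants: 22 (3R,5aR,6R,7S,9aR)-6-{2-[(1R,3aR,5S,8aR)-1-hydroxy-1,4,4,6-tetramethyl-1,2,3,3a,4,5,8,8a-octahydroazulen-5-yl]ethyl}-2,2,5a,7-tetramethyldecahydro-1-benzoxepine-3,7-diol
Product: 23 (5aR,6R,7S,9aR)-7-hydroxy-6-{2-[(1R,3aR,5S,8aR)-1-hydroxy-1,4,4,6-tetramethyl-1,2,3,3a,4,5,8,8a-octahydroazulen-5-yl]ethyl}-2,2,5a,7-tetramethyloctahydro-1-benzoxepin-3(2H)-one
Conditions: Dess–Martin periodinane, CH2Cl2, rt
Reagents that add atoms: none
Why: Dess–Martin oxidation converts the only secondary alcohol into the C3 ketone while both tertiary alcohols and the alkene are untouched.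

**Compound list**

1 | 2,4,4-trimethylcyclohex-2-en-1-one | CC1=CC(C)(C)CCC1=O | starting material
2 | trimethyl[(4,4,6-trimethylcyclohexa-1,5-dien-1-yl)oxy]silane | CC1=CC(C)(C)CC=C1O[Si](C)(C)C | intermediate
3 | trimethyl[(2,4,4-trimethylbicyclo[4.1.0]hept-2-en-1-yl)oxy]silane (racemic) | CC1=CC(C)(C)CC2CC12O[Si](C)(C)C | intermediate
4 | 6-chloro-2,4,4-trimethylcyclohept-2-en-1-one (racemic) | CC1=CC(C)(C)CC(Cl)CC1=O | intermediate (not isolated)
5 | 2,4,4-trimethylcyclohepta-2,6-dien-1-one | CC1=CC(C)(C)CC=CC1=O | intermediate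
6 | tert-butyl(dimethyl)[(5,5,7-trimethylcyclohepta-1,3,6-trien-1-yl)oxy]silane | CC1=CC(C)(C)C=CC=C1O[Si](C)(C)C(C)(C)C | intermediate
7 | but-3-en-2-one (methyl vinyl ketone) | CC(=O)C=C | starting material
8 | (5R)-5-[3-(tert-butyldimethylsilyloxy)but-2-en-1-yl]-2,4,4-trimethylcyclohepta-2,6-dien-1-one | O=C1C(C)=CC(C)(C)[C@H](CC=C(C)O[Si](C)(C)C(C)(C)C)C=C1 | intermediate (not isolated)
9 | (5R)-2,4,4-trimethyl-5-(3-oxobutyl)cyclohepta-2,6-dien-1-one | O=C1C(C)=CC(C)(C)[C@H](CCC(C)=O)C=C1 | intermediate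
10 | (3R,3aR,8aR)-3-hydroxy-3,6,8,8-tetramethyl-2,3,3a,4,8,8a-hexahydroazulen-5(1H)-one | CC1=CC(C)(C)[C@@H]2CC[C@@](C)(O)[C@@H]2CC1=O | intermediate
11 | (1R,3aR,7S,8aR)-1,4,4,6-tetramethyl-1,2,3,3a,4,7,8,8a-octahydroazulene-1,7-diol | CC1=CC(C)(C)[C@@H]2CC[C@@](C)(O)[C@@H]2C[C@@H]1O | intermediate
12 | (1R,3aR,7S,8aR)-7-(ethenyloxy)-1,4,4,6-tetramethyl-1,2,3,3a,4,7,8,8a-octahydroazulen-1-ol | CC1=CC(C)(C)[C@@H]2CC[C@@](C)(O)[C@@H]2C[C@@H]1OC=C | intermediate (not isolated)
13 | 2-[(1R,3aR,5S,8aR)-1-hydroxy-1,4,4,6-tetramethyl-1,2,3,3a,4,5,8,8a-octahydroazulen-5-yl]acetaldehyde | CC1=CC[C@@H]2[C@@H](CC[C@@]2(C)O)C(C)(C)[C@H]1CC=O | intermediate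
14 | dimethyl (2-oxopropyl)phosphonate | COP(=O)(OC)CC(C)=O | starting material
15 | geranyl bromide, (2E)-1-bromo-3,7-dimethylocta-2,6-diene | CC(C)=CCC/C(C)=C/CBr | starting material
16 | dimethyl [(5E)-6,10-dimethyl-2-oxoundeca-5,9-dien-1-yl]phosphonate | COP(=O)(OC)CC(=O)CC/C=C(\C)CCC=C(C)C | intermediate
17 | dimethyl (4-{(2R,3R)-3-[2-((2R)-3,3-dimethyloxiran-2-yl)ethyl]-3-methyloxiran-2-yl}-2-oxobutyl)phosphonate | COP(=O)(OC)CC(=O)CC[C@H]1O[C@]1(C)CC[C@H]1OC1(C)C | intermediate
18 | (4E)-enone from the union: 1-(diepoxide side chain)-6-(hydroazulenyl)hex-4-en-3-one, full name in step 11 | CC1=CC[C@@H]2[C@@H](CC[C@@]2(C)O)C(C)(C)[C@H]1C/C=C/C(=O)CC[C@H]1O[C@]1(C)CC[C@H]1OC1(C)C | intermediate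
19 | (3Z)-triethylsilyl enol ether of 18 after 1,4-reduction, full name in step 12 | CC1=CC[C@@H]2[C@@H](CC[C@@]2(C)O)C(C)(C)[C@H]1CC/C=C(\O[Si](CC)(CC)CC)CC[C@H]1O[C@]1(C)CC[C@H]1OC1(C)C | intermediate
20 | 3-O,1'-O-bis(triethylsilyl) ether of 21 | CC1=CC[C@@H]2[C@@H](CC[C@@]2(C)O[Si](CC)(CC)CC)C(C)(C)[C@H]1CC[C@@H]1[C@@]2(C)CC[C@@H](O[Si](CC)(CC)CC)C(C)(C)O[C@@H]2CCC1=O | intermediate (not isolated)
21 | (3R,5aR,6R,9aR)-3-hydroxy-6-{2-[(1R,3aR,5S,8aR)-1-hydroxy-1,4,4,6-tetramethyl-1,2,3,3a,4,5,8,8a-octahydroazulen-5-yl]ethyl}-2,2,5a-trimethyloctahydro-1-benzoxepin-7(2H)-one | CC1=CC[C@@H]2[C@@H](CC[C@@]2(C)O)C(C)(C)[C@H]1CC[C@@H]1[C@@]2(C)CC[C@@H](O)C(C)(C)O[C@@H]2CCC1=O | intermediate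
22 | (3R,5aR,6R,7S,9aR)-6-{2-[(1R,3aR,5S,8aR)-1-hydroxy-1,4,4,6-tetramethyl-1,2,3,3a,4,5,8,8a-octahydroazulen-5-yl]ethyl}-2,2,5a,7-tetramethyldecahydro-1-benzoxepine-3,7-diol | CC1=CC[C@@H]2[C@@H](CC[C@@]2(C)O)C(C)(C)[C@H]1CC[C@@H]1[C@@]2(C)CC[C@@H](O)C(C)(C)O[C@@H]2CC[C@]1(C)O | intermediate
23 | (5aR,6R,7S,9aR)-7-hydroxy-6-{2-[(1R,3aR,5S,8aR)-1-hydroxy-1,4,4,6-tetramethyl-1,2,3,3a,4,5,8,8a-octahydroazulen-5-yl]ethyl}-2,2,5a,7-tetramethyloctahydro-1-benzoxepin-3(2H)-one | CC1=CC[C@@H]2[C@@H](CC[C@@]2(C)O)C(C)(C)[C@H]1CC[C@@H]1[C@@]2(C)CCC(=O)C(C)(C)O[C@@H]2CC[C@]1(C)O | target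

**Step count and risks**

Total: 15 steps. Longest linear sequence: 13 steps (steps 1–8, then 11–15); the left chain (steps 9–10) joins at step 11.

Step 5, the new asymmetric vinylogous Mukaiyama–Michael addition. It may fail through attack at the α-carbon instead of the γ-carbon, through a second aldol-type ring closure onto the silylated dienone, or through poor face selection. The fallback uses known chemistry only, sets out from 1 and comes back at 9. Compound 1 is dehydrogenated with 2-iodoxybenzoic acid to 2,4,4-trimethylcyclohexa-2,5-dien-1-one F1. Copper-catalysed asymmetric conjugate addition of di(but-3-enyl)zinc (Cu(OTf)2, chiral phosphoramidite) to the less substituted enone arm, with TMSOTf trapping of the zinc enolate, gives trimethyl{[(3R)-3-(but-3-en-1-yl)-4,4,6-trimethylcyclohexa-1,5-dien-1-yl]oxy}silane F2. Simmons–Smith cyclopropanation of the enol ether gives the siloxycyclopropane F3, FeCl3 opens it to the ring-enlarged chloro ketone F4, and NaOAc eliminates to (5R)-5-(but-3-en-1-yl)-2,4,4-trimethylcyclohepta-2,6-dien-1-one F5. Tsuji–Wacker oxidation (PdCl2, CuCl, O2, DMF–H2O) of the terminal alkene then gives 9.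

Step 6, the SmI2 ketyl–enone cyclization. The cross-conjugated dienone may be reduced in competition with ketyl formation, and 10 may be over-reduced. The fallback sets out from 8 (kept by a neutral work-up in step 5) and comes back at 10. Hydrogen-atom transfer from an iron hydride (Fe(acac)3, PhSiH3, EtOH) to the electron-rich silyl enol ether gives an α-silyloxy radical that adds to the enone in a polarity-matched conjugate addition. The product is the tert-butyldimethylsilyl ether of 10, F6, and TBAF then gives 10. The carbinol epimer ratio is less certain in this mode and may need a separation.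

Step 13, the epoxide cascade. Mono-cyclised material, smaller cyclic ethers or protodesilylation of the enol ether could dominate on this large substrate. The fallback cyclises first and couples second; it sets out from 17, uses 13, and comes back at 21. TESOTf and Et3N convert 17 into its phosphonate-bearing silyl enol ether F7, whose regiochemistry is fixed by the phosphonate. The same TESOTf cascade on this smaller substrate gives the bicyclic keto phosphonate F8. Horner–Wadsworth–Emmons reaction of F8 with 13 gives the exocyclic alkylidene ketone F9. Conjugate reduction with [(Ph3P)CuH]6 and protonation give the 3-O-triethylsilyl ether of 21, F10, and TBAF gives 21.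

**Further compounds**

F1 | step 5 | 2,4,4-trimethylcyclohexa-2,5-dien-1-one | CC1=CC(C)(C)C=CC1=O
F2 | step 5 | trimethyl{[(3R)-3-(but-3-en-1-yl)-4,4,6-trimethylcyclohexa-1,5-dien-1-yl]oxy}silane | CC1=CC(C)(C)[C@H](CCC=C)C=C1O[Si](C)(C)C
F3 | step 5 | {[(5R)-5-(but-3-en-1-yl)-2,4,4-trimethylbicyclo[4.1.0]hept-2-en-1-yl]oxy}trimethylsilane (cyclopropane epimers) | CC1=CC(C)(C)[C@H](CCC=C)C2CC12O[Si](C)(C)C
F4 | step 5 | 5-(but-3-en-1-yl)-6-chloro-2,4,4-trimethylcyclohept-2-en-1-one (C6 epimers) | CC1=CC(C)(C)[C@H](CCC=C)C(Cl)CC1=O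
F5 | step 5 | (5R)-5-(but-3-en-1-yl)-2,4,4-trimethylcyclohepta-2,6-dien-1-one | O=C1C(C)=CC(C)(C)[C@H](CCC=C)C=C1
F6 | step 6 | (3R,3aR,8aR)-3-(tert-butyldimethylsilyloxy)-3,6,8,8-tetramethyl-2,3,3a,4,8,8a-hexahydroazulen-5(1H)-one | CC1=CC(C)(C)[C@@H]2CC[C@@](C)(O[Si](C)(C)C(C)(C)C)[C@@H]2CC1=O
F7 | step 13 | dimethyl (4-{(2R,3R)-3-[2-((2R)-3,3-dimethyloxiran-2-yl)ethyl]-3-methyloxiran-2-yl}-2-(triethylsilyloxy)but-1-en-1-yl)phosphonate | COP(=O)(OC)C=C(O[Si](CC)(CC)CC)CC[C@H]1O[C@]1(C)CC[C@H]1OC1(C)C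
F8 | step 13 | dimethyl [(3R,5aS,9aR)-2,2,5a-trimethyl-7-oxo-3-(triethylsilyloxy)decahydro-1-benzoxepin-6-yl]phosphonate (C6 epimers) | COP(=O)(OC)C1[C@@]2(C)CC[C@@H](O[Si](CC)(CC)CC)C(C)(C)O[C@@H]2CCC1=O
F9 | step 13 | (3R,5aR,9aR)-6-{2-[(1R,3aR,5S,8aR)-1-hydroxy-1,4,4,6-tetramethyl-1,2,3,3a,4,5,8,8a-octahydroazulen-5-yl]ethylidene}-2,2,5a-trimethyl-3-(triethylsilyloxy)octahydro-1-benzoxepin-7(2H)-one (E expected) | CC1=CC[C@@H]2[C@@H](CC[C@@]2(C)O)C(C)(C)[C@H]1CC=C1[C@@]2(C)CC[C@@H](O[Si](CC)(CC)CC)C(C)(C)O[C@@H]2CCC1=O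
F10 | step 13 | 3-O-triethylsilyl ether of 21 | CC1=CC[C@@H]2[C@@H](CC[C@@]2(C)O)C(C)(C)[C@H]1CC[C@@H]1[C@@]2(C)CC[C@@H](O[Si](CC)(CC)CC)C(C)(C)O[C@@H]2CCC1=O
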